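**Retrosynthetic overview**
1. Target ⇒ (desilylation, C11 acetylation, decarboxylative methylenation) an α-carboxy ε-lactone ⇒ transannular 7-exo opening of an (11S,12S)-epoxide by a C15 malonic acid (C12–O bond, inversion at C12).
2. 14-membered carbocycle ⇒ acyclic ynal by a zerovalent-nickel reductive alkyne–aldehyde macrocyclization (C3–C4 bond, 4E olefin and C3 carbinol in one step), in place of the usual NHK or metathesis closure.
3. Ynal ⇒ enal + dimethyl malonate (organocatalytic Michael addition, sets C1); C5–C6 by copper-catalysed propyne/allyl bromide coupling; epoxide by Shi epoxidation.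
4. C1–C14 chain ⇒ neryl acetate (C6–C11, 7Z olefin) by oxidative cleavage, isopropenyl Grignard addition, Johnson–Claisen rearrangement (E-C11=C12) and a two-carbon Wittig extension.
5. Ring order: carbocycle first (step 12), seven-membered lactone second (step 13).

Assumption: cembrane-type numbering is used (C1 = ring CH carrying C15(=C17H2)–C16(=O)O; C3 = carbinol; C4=C5 and C7=C8 olefins; C11 = acetoxy carbon; C12 = methyl-bearing lactone carbon). The target is (1R,3R,4E,7Z,11S,12R). The L-fructose-derived Shi ketone is taken as a purchasable catalyst.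

**Step 1**
Reactants: 1 neryl acetate
Product: 2 (2Z)-5-(3,3-dimethyloxiran-2-yl)-3-methylpent-2-en-1-yl acetate (racemic)
Conditions: mCPBA (1.05 equiv), CH2Cl2, 0 °C
Reagents that add atoms: mCPBA (3-chloroperoxybenzoic acid), OOC(=O)c1cccc(Cl)c1
Why: Prilezhaev epoxidation is selective for the electron-rich 6,7-olefin because the 2,3-olefin is deactivated by the allylic acetate; the racemic epoxide carbon is destroyed in step 2.

**Step 2**
Reactants: 2 (2Z)-5-(3,3-dimethyloxiran-2-yl)-3-methylpent-2-en-1-yl acetate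
Product: 4 (2Z)-3-methyl-6-oxohex-2-en-1-yl acetate, via glycol 3 (not isolated)
Conditions: H5IO6 (1.2 equiv), THF/H2O, 0 °C to rt
Reagents that add atoms: none
Why: Acid-mediated epoxide hydrolysis (water enters at the tertiary carbon) followed by Malaprade glycol cleavage releases acetone and leaves the C11 aldehyde; no stereocenter is involved.

**Step 3**
Reactants: 4 (2Z)-3-methyl-6-oxohex-2-en-1-yl acetate; 5 isopropenylmagnesium bromide
Product: 6 (2Z)-6-hydroxy-3,7-dimethylocta-2,7-dien-1-yl acetate (racemic at the carbinol)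
Conditions: THF, −78 °C; then aq. NH4Cl
Reagents that add atoms: none
Why: Grignard 1,2-addition to the aldehyde is far faster than attack on the acetate at −78 °C; the carbinol is left racemic because it becomes sp2 in step 4.

**Step 4**
Reactants: 6 (2Z)-6-hydroxy-3,7-dimethylocta-2,7-dien-1-yl acetate; 7 trimethyl orthoacetate
Product: 9 methyl (4E,8Z)-10-acetoxy-4,8-dimethyldeca-4,8-dienoate, via ketene acetal 8 (not isolated)
Conditions: MeC(OMe)3 (7 equiv), EtCO2H (5 mol %), 110 °C, MeOH distilled off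
Reagents that add atoms: none
Why: Johnson–Claisen rearrangement through a chair transition state with the C10 chain equatorial forms the C13–C14 bond and sets the (E)-C11=C12 olefin (typically >95:5).

**Step 5**
Reactants: 9 methyl (4E,8Z)-10-acetoxy-4,8-dimethyldeca-4,8-dienoate
Product: 10 methyl 3-[(2S,3S)-3-[(3Z)-5-acetoxy-3-methylpent-3-en-1-yl]-2-methyloxiran-2-yl]propanoate
Conditions: 1,2:4,5-di-O-isopropylidene-β-L-erythro-2,3-hexodiulo-2,6-pyranose (L-fructose-derived Shi ketone, 30 mol %), KHSO5 (as 2KHSO5·KHSO4·K2SO4), K2CO3, Bu4NHSO4, MeCN/(MeO)2CH2–aq. Na2B4O7 buffer, 0 °C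
Reagents that add atoms: potassium peroxymonosulfate KHSO5, [K+].[O-]S(=O)(=O)OO
Why: Shi asymmetric epoxidation by the chiral dioxirane (spiro transition state) oxidizes the isolated E-trisubstituted olefin while the C7=C8 olefin is deactivated by its allylic acetate, and the L-series ketone gives the (11S,12S)-epoxide (about 90–95 % ee expected), which fixes C11 and, after inversion in step 13, C12.

**Step 6**
Reactants: 10 methyl 3-[(2S,3S)-3-[(3Z)-5-acetoxy-3-methylpent-3-en-1-yl]-2-methyloxiran-2-yl]propanoate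
Product: 11 methyl 3-[(2S,3S)-3-[(3Z)-5-hydroxy-3-methylpent-3-en-1-yl]-2-methyloxiran-2-yl]propanoate
Conditions: K2CO3 (0.2 equiv), MeOH, 0 °C
Reagents that add atoms: none
Why: Zemplén-type methanolysis removes the allylic acetate; the methyl ester exchange is degenerate and the trisubstituted epoxide is inert to methoxide at 0 °C.

**Step 7**
Reactants: 11 methyl 3-[(2S,3S)-3-[(3Z)-5-hydroxy-3-methylpent-3-en-1-yl]-2-methyloxiran-2-yl]propanoate
Product: 12 methyl 3-[(2S,3S)-3-[(3Z)-5-bromo-3-methylpent-3-en-1-yl]-2-methyloxiran-2-yl]propanoate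
Conditions: CBr4, PPh3, 2,6-lutidine, CH2Cl2, −20 °C
Reagents that add atoms: tetrabromomethane, BrC(Br)(Br)Br
Why: Appel reaction converts the primary allylic alcohol into the bromide by SN2 displacement of the oxyphosphonium group under neutral conditions, which keeps the Z olefin and the epoxide.

**Step 8**
Reactants: 12 methyl 3-[(2S,3S)-3-[(3Z)-5-bromo-3-methylpent-3-en-1-yl]-2-methyloxiran-2-yl]propanoate; 13 propyne
Product: 14 methyl 3-[(2S,3S)-2-methyl-3-[(3Z)-3-methyloct-3-en-6-yn-1-yl]oxiran-2-yl]propanoate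
Conditions: propyne (excess), CuI (copper monoiodide, 20 mol %), K2CO3 (2 equiv), DMF, 0 °C to rt
Reagents that add atoms: none
Why: Copper-catalysed alkynyl–allyl coupling, in which the copper acetylide of propyne displaces the primary allylic bromide at the unhindered carbon (SN2, no π-allyl intermediate, so 7Z is kept), gives the skipped enyne.

**Step 9**
Reactants: 14 methyl 3-[(2S,3S)-2-methyl-3-[(3Z)-3-methyloct-3-en-6-yn-1-yl]oxiran-2-yl]propanoate
Product: 15 3-[(2S,3S)-2-methyl-3-[(3Z)-3-methyloct-3-en-6-yn-1-yl]oxiran-2-yl]propanal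
Conditions: iBu2AlH (1.1 equiv), CH2Cl2, −78 °C; MeOH, then aq. KNaC4H4O6
Reagents that add atoms: none
Why: Partial ester reduction stops at the aluminium hemiacetal at −78 °C and gives the aldehyde on work-up; alkyne and epoxide are untouched.

**Step 10**
Reactants: 15 3-[(2S,3S)-2-methyl-3-[(3Z)-3-methyloct-3-en-6-yn-1-yl]oxiran-2-yl]propanal; 16 (triphenylphosphoranylidene)acetaldehyde
Product: 17 (2E)-5-[(2S,3S)-2-methyl-3-[(3Z)-3-methyloct-3-en-6-yn-1-yl]oxiran-2-yl]pent-2-enal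
Conditions: toluene, 80 °C
Reagents that add atoms: none
Why: Wittig olefination with the stabilized formyl ylide gives the (E)-enal and adds C2 and C3.

**Step 11**
Reactants: 17 (2E)-5-[(2S,3S)-2-methyl-3-[(3Z)-3-methyloct-3-en-6-yn-1-yl]oxiran-2-yl]pent-2-enal; 18 dimethyl malonate
Product: 19 dimethyl 2-[(3R)-1-[(2S,3S)-2-methyl-3-[(3Z)-3-methyloct-3-en-6-yn-1-yl]oxiran-2-yl]-5-oxopentan-3-yl]malonate
Conditions: (S)-2-[diphenyl(trimethylsilyloxy)methyl]pyrrolidine (10 mol %), PhCO2H (10 mol %), EtOH, 0 °C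
Reagents that add atoms: none
Why: Jørgensen–Hayashi iminium-ion catalysis, in which the (S)-catalyst forms an E,s-trans iminium ion whose diphenyl(silyloxy)methyl group blocks one face of C1 so that malonate adds from the other face, sets C1 as R (about 90 % ee expected for a β-alkyl enal; minor isomers become separable diastereomers).

**Step 12**
Reactants: 19 dimethyl 2-[(3R)-1-[(2S,3S)-2-methyl-3-[(3Z)-3-methyloct-3-en-6-yn-1-yl]oxiran-2-yl]-5-oxopentan-3-yl]malonate
Product: 20 dimethyl 2-[(1S,4Z,7E,9R,11R,14S)-4,8,14-trimethyl-9-(triethylsilyloxy)-15-oxabicyclo[12.1.0]pentadeca-4,7-dien-11-yl]malonate (14-membered carbocycle; C3–OSiEt3, 4E, 7Z, 11,12-epoxide)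
Conditions: Ni(cod)2 (20 mol %) premixed with 1,3-bis(2,4,6-trimethylphenyl)imidazol-2-ylidene (20 mol %), Et3SiH (3 equiv), THF (2 mM), slow addition of 19 over 8 h, rt
Reagents that add atoms: triethylsilane, CC[SiH](CC)CC
Why: Nickel-catalysed reductive alkyne–aldehyde macrocyclization (Montgomery type), in which oxidative cyclization at zerovalent nickel with the small carbene ligand places the new C3–C4 bond at the methyl-bearing alkyne carbon (endocyclic, 14-membered) and Si–H σ-bond metathesis with C–H reductive elimination adds C3 and H syn across the alkyne, gives the 4E olefin and the silylated C3 carbinol, whose configuration is set by macrocyclic 1,3-induction from C1 (3R expected as the major isomer but not assured; to be confirmed by Mosher analysis).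

**Step 13**
Reactants: 20 dimethyl 2-[(1S,4Z,7E,9R,11R,14S)-4,8,14-trimethyl-9-(triethylsilyloxy)-15-oxabicyclo[12.1.0]pentadeca-4,7-dien-11-yl]malonate
Product: 22 (1R,3R,4E,7Z,11S,12R)-11-hydroxy-4,8,12-trimethyl-14-oxo-3-(triethylsilyloxy)-13-oxabicyclo[10.3.2]heptadeca-4,7-diene-15-carboxylic acid (C15 epimers), via malonic diacid 21 (not isolated)
Conditions: LiOH (5 equiv), THF/MeOH/H2O, 0 °C to rt; 1 M HCl to pH 3 at 0 °C, extraction; then pyridinium p-toluenesulfonate (5 mol %), CH2Cl2, rt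
Reagents that add atoms: lithium hydroxide, [Li+].[OH-]
Why: Saponification to the malonic acid followed by transannular acid-catalysed 7-exo epoxide opening by a carboxyl group at the more substituted C12 with inversion (12S to 12R) closes the ε-lactone and frees the C11 hydroxyl with its configuration unchanged.

**Step 14**
Reactants: 22 (1R,3R,4E,7Z,11S,12R)-11-hydroxy-4,8,12-trimethyl-14-oxo-3-(triethylsilyloxy)-13-oxabicyclo[10.3.2]heptadeca-4,7-diene-15-carboxylic acid
Product: 24 (1R,3R,4E,7Z,11S,12R)-11-hydroxy-4,8,12-trimethyl-15-methylidene-3-(triethylsilyloxy)-13-oxabicyclo[10.3.2]heptadeca-4,7-dien-14-one, via Mannich base 23 (not isolated)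
Conditions: 37 % aq. CH2O, Et2NH (1.5 equiv), THF, rt then 60 °C
Reagents that add atoms: formaldehyde, C=O
Why: Mannich reaction at the malonic-type carbon C15 followed by decarboxylative elimination of diethylamine (decarboxylative methylenation) installs the exocyclic methylene and removes the C15 stereocenter.

**Step 15**
Reactants: 24 (1R,3R,4E,7Z,11S,12R)-11-hydroxy-4,8,12-trimethyl-15-methylidene-3-(triethylsilyloxy)-13-oxabicyclo[10.3.2]heptadeca-4,7-dien-14-one
Product: 25 (1R,3R,4E,7Z,11S,12R)-4,8,12-trimethyl-15-methylidene-14-oxo-3-(triethylsilyloxy)-13-oxabicyclo[10.3.2]heptadeca-4,7-dien-11-yl acetate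
Conditions: Ac2O, 4-(dimethylamino)pyridine (cat.), pyridine, CH2Cl2, rt
Reagents that add atoms: acetic anhydride, CC(=O)OC(C)=O
Why: Nucleophile-catalysed acylation of the only free hydroxyl (C11) proceeds with retention, C3 being protected as its triethylsilyl ether.

**Step 16**
Reactants: 25 (1R,3R,4E,7Z,11S,12R)-4,8,12-trimethyl-15-methylidene-14-oxo-3-(triethylsilyloxy)-13-oxabicyclo[10.3.2]heptadeca-4,7-dien-11-yl acetate
Product: 26 (1R,3R,4E,7Z,11S,12R)-3-hydroxy-4,8,12-trimethyl-15-methylidene-14-oxo-13-oxabicyclo[10.3.2]heptadeca-4,7-dien-11-yl acetate (target, CNP0130972.5)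
Conditions: HF·pyridine, THF/pyridine, 0 °C
Reagents that add atoms: none
Why: Fluoride-mediated cleavage of the triethylsilyl ether under buffered, non-basic conditions frees the C3 alcohol without touching the acetate or the α-methylene lactone and avoids translactonization.

**Compound list**
1 | neryl acetate, (2Z)-3,7-dimethylocta-2,6-dien-1-yl acetate | CC(C)=CCC/C(C)=C\COC(C)=O | starting material
2 | (2Z)-5-(3,3-dimethyloxiran-2-yl)-3-methylpent-2-en-1-yl acetate (racemic) | CC1(C)OC1CC/C(C)=C\COC(C)=O | intermediate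
3 | (2Z)-6,7-dihydroxy-3,7-dimethyloct-2-en-1-yl acetate (racemic glycol) | CC(C)(O)C(O)CC/C(C)=C\COC(C)=O | intermediate (not isolated)
4 | (2Z)-3-methyl-6-oxohex-2-en-1-yl acetate | O=CCC/C(C)=C\COC(C)=O | intermediate
5 | isopropenylmagnesium bromide, CH2=C(CH3)MgBr | CC(=C)[Mg]Br | starting material
6 | (2Z)-6-hydroxy-3,7-dimethylocta-2,7-dien-1-yl acetate (racemic at C6) | CC(=C)C(O)CC/C(C)=C\COC(C)=O | intermediate
7 | trimethyl orthoacetate (1,1,1-trimethoxyethane) | CC(OC)(OC)OC | starting material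
8 | (2Z)-6-[(1-methoxyethenyl)oxy]-3,7-dimethylocta-2,7-dien-1-yl acetate (mixed ketene acetal) | C=C(OC)OC(CC/C(C)=C\COC(C)=O)C(C)=C | intermediate (not isolated)
9 | methyl (4E,8Z)-10-acetoxy-4,8-dimethyldeca-4,8-dienoate | COC(=O)CC/C(C)=C/CC/C(C)=C\COC(C)=O | intermediate
10 | methyl 3-[(2S,3S)-3-[(3Z)-5-acetoxy-3-methylpent-3-en-1-yl]-2-methyloxiran-2-yl]propanoate | COC(=O)CC[C@]1(C)O[C@H]1CC/C(C)=C\COC(C)=O | intermediate
11 | methyl 3-[(2S,3S)-3-[(3Z)-5-hydroxy-3-methylpent-3-en-1-yl]-2-methyloxiran-2-yl]propanoate | COC(=O)CC[C@]1(C)O[C@H]1CC/C(C)=C\CO | intermediate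
12 | methyl 3-[(2S,3S)-3-[(3Z)-5-bromo-3-methylpent-3-en-1-yl]-2-methyloxiran-2-yl]propanoate | COC(=O)CC[C@]1(C)O[C@H]1CC/C(C)=C\CBr | intermediate
13 | propyne | CC#C | starting material
14 | methyl 3-[(2S,3S)-2-methyl-3-[(3Z)-3-methyloct-3-en-6-yn-1-yl]oxiran-2-yl]propanoate | COC(=O)CC[C@]1(C)O[C@H]1CC/C(C)=C\CC#CC | intermediate
15 | 3-[(2S,3S)-2-methyl-3-[(3Z)-3-methyloct-3-en-6-yn-1-yl]oxiran-2-yl]propanal | O=CCC[C@]1(C)O[C@H]1CC/C(C)=C\CC#CC | intermediate
16 | (triphenylphosphoranylidene)acetaldehyde | O=CC=P(c1ccccc1)(c1ccccc1)c1ccccc1 | starting material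
17 | (2E)-5-[(2S,3S)-2-methyl-3-[(3Z)-3-methyloct-3-en-6-yn-1-yl]oxiran-2-yl]pent-2-enal | O=C/C=C/CC[C@]1(C)O[C@H]1CC/C(C)=C\CC#CC | intermediate
18 | dimethyl malonate | COC(=O)CC(=O)OC | starting material
19 | dimethyl 2-[(3R)-1-[(2S,3S)-2-methyl-3-[(3Z)-3-methyloct-3-en-6-yn-1-yl]oxiran-2-yl]-5-oxopentan-3-yl]malonate | O=CC[C@@H](CC[C@]1(C)O[C@H]1CC/C(C)=C\CC#CC)C(C(=O)OC)C(=O)OC | intermediate
20 | dimethyl 2-[(1S,4Z,7E,9R,11R,14S)-4,8,14-trimethyl-9-(triethylsilyloxy)-15-oxabicyclo[12.1.0]pentadeca-4,7-dien-11-yl]malonate | COC(=O)C(C(=O)OC)[C@H]1C[C@@H](O[Si](CC)(CC)CC)/C(C)=C/C/C=C(/C)CC[C@@H]2O[C@@]2(C)CC1 | intermediate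
21 | 2-[(1S,4Z,7E,9R,11R,14S)-4,8,14-trimethyl-9-(triethylsilyloxy)-15-oxabicyclo[12.1.0]pentadeca-4,7-dien-11-yl]malonic acid | OC(=O)C(C(=O)O)[C@H]1C[C@@H](O[Si](CC)(CC)CC)/C(C)=C/C/C=C(/C)CC[C@@H]2O[C@@]2(C)CC1 | intermediate (not isolated)
22 | (1R,3R,4E,7Z,11S,12R)-11-hydroxy-4,8,12-trimethyl-14-oxo-3-(triethylsilyloxy)-13-oxabicyclo[10.3.2]heptadeca-4,7-diene-15-carboxylic acid (C15 epimers) | OC(=O)C1C(=O)O[C@]2(C)CC[C@@H]1C[C@@H](O[Si](CC)(CC)CC)/C(C)=C/C/C=C(/C)CC[C@@H]2O | intermediate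
23 | (1R,3R,4E,7Z,11S,12R)-15-[(diethylamino)methyl]-11-hydroxy-4,8,12-trimethyl-14-oxo-3-(triethylsilyloxy)-13-oxabicyclo[10.3.2]heptadeca-4,7-diene-15-carboxylic acid (Mannich base) | CCN(CC)CC1(C(=O)O)C(=O)O[C@]2(C)CC[C@@H]1C[C@@H](O[Si](CC)(CC)CC)/C(C)=C/C/C=C(/C)CC[C@@H]2O | intermediate (not isolated)
24 | (1R,3R,4E,7Z,11S,12R)-11-hydroxy-4,8,12-trimethyl-15-methylidene-3-(triethylsilyloxy)-13-oxabicyclo[10.3.2]heptadeca-4,7-dien-14-one | C=C1C(=O)O[C@]2(C)CC[C@@H]1C[C@@H](O[Si](CC)(CC)CC)/C(C)=C/C/C=C(/C)CC[C@@H]2O | intermediate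
25 | (1R,3R,4E,7Z,11S,12R)-4,8,12-trimethyl-15-methylidene-14-oxo-3-(triethylsilyloxy)-13-oxabicyclo[10.3.2]heptadeca-4,7-dien-11-yl acetate | C=C1C(=O)O[C@]2(C)CC[C@@H]1C[C@@H](O[Si](CC)(CC)CC)/C(C)=C/C/C=C(/C)CC[C@@H]2OC(C)=O | intermediate
26 | (1R,3R,4E,7Z,11S,12R)-3-hydroxy-4,8,12-trimethyl-15-methylidene-14-oxo-13-oxabicyclo[10.3.2]heptadeca-4,7-dien-11-yl acetate | C=C1C(=O)O[C@]2(C)CC[C@@H]1C[C@@H](O)/C(C)=C/C/C=C(/C)CC[C@@H]2OC(C)=O | target

**Totals**
Total step count: 16. Longest linear sequence: 16 steps (1 to 26).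

**Three steps most likely to fail**

Step 12 (highest risk). The nickel macrocyclization may close the 13-membered exocyclic isomer instead, may give the wrong C3 epimer, or may be slowed by the acidic malonate. The fallback sets out from 14 and comes back at 20, replacing the alkyne–aldehyde coupling by a vinyl iodide–aldehyde Nozaki–Hiyama–Kishi closure. Hydrozirconation of 14 with Cp2Zr(H)Cl and iodinolysis with I2 gives methyl 3-[(2S,3S)-3-[(3Z,6E)-7-iodo-3-methylocta-3,6-dien-1-yl]-2-methyloxiran-2-yl]propanoate F5. The conditions of steps 9 to 11 then give 3-[(2S,3S)-3-[(3Z,6E)-7-iodo-3-methylocta-3,6-dien-1-yl]-2-methyloxiran-2-yl]propanal F6, then (2E)-5-[(2S,3S)-3-[(3Z,6E)-7-iodo-3-methylocta-3,6-dien-1-yl]-2-methyloxiran-2-yl]pent-2-enal F7, then dimethyl 2-[(3R)-1-[(2S,3S)-3-[(3Z,6E)-7-iodo-3-methylocta-3,6-dien-1-yl]-2-methyloxiran-2-yl]-5-oxopentan-3-yl]malonate F8. CrCl2 with catalytic NiCl2 in DMSO/THF at high dilution closes the ring with retention of the vinyl geometry; a chiral sulfonamide–oxazoline ligand of the Kishi type can be added if reagent control at C3 is needed. This gives dimethyl 2-[(1S,4Z,7E,9R,11R,14S)-9-hydroxy-4,8,14-trimethyl-15-oxabicyclo[12.1.0]pentadeca-4,7-dien-11-yl]malonate F9, which is silylated at once with Et3SiCl/imidazole (to forestall δ-lactonization onto the malonate) to return to 20.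

Step 13. The saponification may be slow, the silyl ether may be lost in the acidic phase, or the protonated epoxide may be intercepted by a ring olefin. The fallback sets out from 17 and comes back at 22, using ester participation instead of a free acid. The Michael addition of step 11 run with di-tert-butyl malonate gives di-tert-butyl 2-[(3R)-1-[(2S,3S)-2-methyl-3-[(3Z)-3-methyloct-3-en-6-yn-1-yl]oxiran-2-yl]-5-oxopentan-3-yl]malonate F10. The macrocyclization of step 12 gives di-tert-butyl 2-[(1S,4Z,7E,9R,11R,14S)-4,8,14-trimethyl-9-(triethylsilyloxy)-15-oxabicyclo[12.1.0]pentadeca-4,7-dien-11-yl]malonate F11. BF3·OEt2 in CH2Cl2 at −78 °C then makes a tert-butyl ester carbonyl open the epoxide at C12 (7-exo, inversion) with loss of 2-methylpropene; the second tert-butyl ester is cleaved under the same conditions, giving 22 without hydroxide or aqueous acid.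

Step 5. The Shi epoxidation may not discriminate well enough between the two trisubstituted olefins, and its ee (about 90 %) is the weakest in the route. The fallback sets out from 1 and comes back at 10, using a hydroxyl-directed Sharpless epoxidation. SeO2 (cat.)/tBuOOH oxidizes the (E)-methyl group of 1 to (2Z,6E)-8-hydroxy-3,7-dimethylocta-2,6-dien-1-yl acetate F1. Ti(OiPr)4, L-(+)-diethyl tartrate, tBuOOH and 4 Å sieves in CH2Cl2 at −20 °C give [(2S,3S)-3-[(3Z)-5-acetoxy-3-methylpent-3-en-1-yl]-2-methyloxiran-2-yl]methanol F2. Dess–Martin oxidation gives (2R,3S)-3-[(3Z)-5-acetoxy-3-methylpent-3-en-1-yl]-2-methyloxirane-2-carbaldehyde F3 (the descriptor changes by priority only). Wittig reaction with Ph3P=CHCO2Me gives methyl (2E)-3-[(2S,3S)-3-[(3Z)-5-acetoxy-3-methylpent-3-en-1-yl]-2-methyloxiran-2-yl]prop-2-enoate F4. Diimide (2-nitrobenzenesulfonohydrazide, Et3N) saturates only the disubstituted enoate olefin and gives 10.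

**Further compounds**
F1 | step 5 | (2Z,6E)-8-hydroxy-3,7-dimethylocta-2,6-dien-1-yl acetate | OC/C(C)=C/CC/C(C)=C\COC(C)=O
F2 | step 5 | [(2S,3S)-3-[(3Z)-5-acetoxy-3-methylpent-3-en-1-yl]-2-methyloxiran-2-yl]methanol | OC[C@]1(C)O[C@H]1CC/C(C)=C\COC(C)=O
F3 | step 5 | (2R,3S)-3-[(3Z)-5-acetoxy-3-methylpent-3-en-1-yl]-2-methyloxirane-2-carbaldehyde | O=C[C@]1(C)O[C@H]1CC/C(C)=C\COC(C)=O
F4 | step 5 | methyl (2E)-3-[(2S,3S)-3-[(3Z)-5-acetoxy-3-methylpent-3-en-1-yl]-2-methyloxiran-2-yl]prop-2-enoate | COC(=O)/C=C/[C@]1(C)O[C@H]1CC/C(C)=C\COC(C)=O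
F5 | step 12 | methyl 3-[(2S,3S)-3-[(3Z,6E)-7-iodo-3-methylocta-3,6-dien-1-yl]-2-methyloxiran-2-yl]propanoate | COC(=O)CC[C@]1(C)O[C@H]1CC/C(C)=C\C/C=C(\C)I
F6 | step 12 | 3-[(2S,3S)-3-[(3Z,6E)-7-iodo-3-methylocta-3,6-dien-1-yl]-2-methyloxiran-2-yl]propanal | O=CCC[C@]1(C)O[C@H]1CC/C(C)=C\C/C=C(\C)I
F7 | step 12 | (2E)-5-[(2S,3S)-3-[(3Z,6E)-7-iodo-3-methylocta-3,6-dien-1-yl]-2-methyloxiran-2-yl]pent-2-enal | O=C/C=C/CC[C@]1(C)O[C@H]1CC/C(C)=C\C/C=C(\C)I
F8 | step 12 | dimethyl 2-[(3R)-1-[(2S,3S)-3-[(3Z,6E)-7-iodo-3-methylocta-3,6-dien-1-yl]-2-methyloxiran-2-yl]-5-oxopentan-3-yl]malonate | O=CC[C@@H](CC[C@]1(C)O[C@H]1CC/C(C)=C\C/C=C(\C)I)C(C(=O)OC)C(=O)OC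
F9 | step 12 | dimethyl 2-[(1S,4Z,7E,9R,11R,14S)-9-hydroxy-4,8,14-trimethyl-15-oxabicyclo[12.1.0]pentadeca-4,7-dien-11-yl]malonate | COC(=O)C(C(=O)OC)[C@H]1C[C@@H](O)/C(C)=C/C/C=C(/C)CC[C@@H]2O[C@@]2(C)CC1
F10 | step 13 | di-tert-butyl 2-[(3R)-1-[(2S,3S)-2-methyl-3-[(3Z)-3-methyloct-3-en-6-yn-1-yl]oxiran-2-yl]-5-oxopentan-3-yl]malonate | O=CC[C@@H](CC[C@]1(C)O[C@H]1CC/C(C)=C\CC#CC)C(C(=O)OC(C)(C)C)C(=O)OC(C)(C)C
F11 | step 13 | di-tert-butyl 2-[(1S,4Z,7E,9R,11R,14S)-4,8,14-trimethyl-9-(triethylsilyloxy)-15-oxabicyclo[12.1.0]pentadeca-4,7-dien-11-yl]malonate | CC(C)(C)OC(=O)C(C(=O)OC(C)(C)C)[C@H]1C[C@@H](O[Si](CC)(CC)CC)/C(C)=C/C/C=C(/C)CC[C@@H]2O[C@@]2(C)CC1
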